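## Analysis of the target

The target 24 is an acyclic union of two benzene rings through one ether oxygen. Ring A is a benzoic acid (CO2H at C1) with a methoxy group at C2, a 1-acetoxy-3-methylbutyl chain at C3 and the ether oxygen at C6. Ring B carries the ether oxygen at C1′, a free hydroxyl at C2′, a methyl group at C4′ and an (E)-3-oxobut-1-enyl group at C6′. There is one stereocentre, the S-configured benzylic carbinol carbon of the C3 chain; with no second centre to relay chirality it must be set by a reagent, and the only other stereo element is the E enone, the thermodynamically preferred geometry. The sensitive groups are the benzylic acetate, the enone and the masked acid and phenol. The acetate is hydrolysed by base, can ionise in acid, and is expelled whenever the para oxygen at C6 is a free phenoxide. The enone is a Michael acceptor and is reducible, so the chain alkene has to be saturated before it exists. The hard points are the ether flanked by three ortho substituents, the four contiguous substituents C6–C1–C2–C3 of ring A, and the isolated stereocentre. The strategy rests on the C3 chain: CH(O)–CH2–CH(CH3)2 is the dihydro form of ArCH(O)–CH2–C(CH3)=CH2, which is what a benzyl 2-methylallyl ether gives when the allyl group moves from oxygen to the benzylic carbon. The C2 methoxy oxygen sits ortho to that carbon and can hold lithium there, and the ether oxygen ends up as the acetate oxygen.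

## Retrosynthetic reasoning

24 ⇒ 23. The last operation only releases the carboxylic acid and the ring B phenol. Both are masked by acid-labile groups (tert-butyl ester, methoxymethyl ether), so one treatment frees them and no skeletal bond is made while the acid and phenol are free.

23 ⇒ 22. The Cα=Cβ bond of the enone is cut back to the aryl aldehyde at C6′. A ketone-stabilised ylide reacts only with the aldehyde and gives the E alkene. Placing this step late keeps the Michael acceptor away from the basic, nucleophilic and reductive steps.

22 ⇒ 21. The acetyl C–O bond is cut, leaving the free S alcohol. The acetate is attached only after the diaryl ether exists. A C6 phenoxide para to a benzylic acetate would push the acetate out through a para-quinone methide, and the acetyl group could also migrate to the phenoxide. The free alcohol offers no leaving group.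

21 ⇒ 14 + 20. The ether is cut at O–C1′ of ring B rather than at O–C6 of ring A. C1′ has an ortho formyl group, which is needed for the enone anyway and activates a fluoride for addition–elimination, whereas C6 of ring A has no comparable activation. The forward step has to join a hindered phenoxide to a fluoride that is flanked on both sides.

20 ⇒ 19 ⇒ 18 ⇒ 16 ⇒ 15. In the ring B fragment the formyl carbon is cut off next to fluorine. The forward reaction is a deprotonation adjacent to fluorine, which needs the phenol oxygen masked by a bulky, non-coordinating silyl group (16) so that oxygen does not direct the base to the other side. The silyl group is then exchanged for the methoxymethyl group (19 to 20), because an aryl silyl ether would not survive the carbonate-mediated ether formation.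

14 ⇒ 13 ⇒ 12. The phenol is re-silylated and the isobutyl terminus is traced back to a 2-methylallyl group. Hydrogenation has to spare the benzylic C–O bond and desilylation has to spare the ester.

12 ⇒ 9. This is the strategic cut: the bond between the benzylic carbon and the chain CH2 is broken and the allyl unit is returned to oxygen, giving benzyl 2-methylallyl ether 9. One forward step builds the C–C bond and the stereocentre and places the oxygen that later carries the acetyl group. It requires benzylic deprotonation in the presence of an ester and face selection by a chiral ligand on lithium.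

9 ⇒ 7 + 8. The allyl–oxygen bond is cut, a Williamson disconnection to benzylic alcohol 7 and allylic chloride 8.

7 ⇒ 6 ⇒ 5 ⇒ 4 ⇒ 2 ⇒ 1. The remaining steps back to 1 are functional-group operations on a symmetric resorcinol. These are reduction of the aldehyde, methylation of the hindered C2 hydroxyl, silylation of the freer C6 hydroxyl, formylation at C3 (equivalent to C5 in symmetric 2) and tert-butyl ester formation. The formyl group breaks the symmetry and makes the two hydroxyls different enough to be addressed in turn.

## Alternatives that were turned down

Alternative 1: The diaryl ether bond O–C1′ is made intramolecularly from depside A2, the ester of the ring A acid with the ring B phenol oxygen. Under a carbonate base in a dipolar aprotic solvent the C6 phenoxide of ring A attacks C1′ through a six-membered spiro anion, and the aryl group moves from the ester oxygen to the phenol oxygen, releasing acid A1.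
- For: intramolecular delivery is the better answer to the tri-ortho-substituted ether, and here this alternative is stronger than the intermolecular substitution of the chosen route. It also gives the free acid directly, so no ester protecting group and no final ester cleavage are needed.
- Against: A2 must already contain the S acetate, so the stereocentre still needs its own method. In A2 the phenoxide is para to the benzylic acetate, so loss of acetate through a para-quinone methide and acetyl transfer to the phenoxide compete directly with the rearrangement.
- Against: the spiro anion on ring B is stabilised by only one ortho formyl group against an alkoxy and a methyl donor. The aryl ester is an active ester open to hydrolysis, and esterifying a di-ortho-substituted acid with a di-ortho-substituted phenol is itself difficult.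
- Comparison: the chosen route accepts an intermolecular ether formation and an ester protecting group. In return the ether is formed on a free alcohol with no leaving group para to the phenoxide, and the route supplies the stereocentre, which this alternative does not.

Alternative 2: The C3–CH(OAc) bond is cut. A nickel catalyst with a chiral bis(oxazoline) and a metallic reductant would couple aryl iodide A4 with racemic α-chloroalkyl acetate A5. Both enantiomers of A5 converge through one radical, giving A3 with chain, acetate and stereocentre in place.
- For: on the side chain this is clearly more step-economical than the chosen route, since it replaces ether formation, rearrangement, hydrogenation and acetylation. It also uses no strong base.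
- Against: A4 needs iodine at C3 of ring A. Iodinating the assembled diaryl ether would favour the more electron-rich ring B or C5, so the iodine would have to be carried from the start through the ether formation.
- Against: the coupling site is ortho to a methoxy group that is itself buttressed by the ester, which is a poor fit for enantioselective radical capture. A5 is a moisture-sensitive α-halo ester. The enantio-determining step falls on the most advanced intermediate, where a modest ee cannot be repaired cheaply.
- Comparison: the chosen strategy costs more steps but sets the stereocentre early on a small molecule, where a shortfall can be seen and corrected by a second method.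

Alternative 3: Both the O–C6 bond and the C1–CO2H bond of ring A are cut. Fluoride would convert ortho-silylaryl triflate A7 into the C1–C6 aryne, the phenoxide of A8 would add at C6, and the C1 aryl anion would be trapped by carbon dioxide A9 to give A6.
- For: it is the most convergent plan. It forms the hindered ether without any activating group and needs no ester protection, and on both points it is stronger than the chosen route. The C2 methoxy group steers the phenoxide to C6, as 3-alkoxyarynes do.
- Against: A7 needs contiguous silyl and triflate groups next to the S acetate, a long preparation that again needs a separate asymmetric step.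
- Against: the aryl anion is flanked by the methoxy group and the new bulky aryloxy group, so protonation competes with capture of A9. A9 also reversibly carbonates the phenoxide of A8 and lowers the nucleophile concentration.
- Against: the bromide in A6 must afterwards be turned into the enone by a Heck reaction on a free acid bearing the benzylic acetate.
- Comparison: the chosen route is longer, but every step other than the rearrangement has close precedent, and the one uncertain step comes early.

Key step: step 7

The enantiomer of the bis(oxazoline) that induces the S configuration is used in step 7; both enantiomers are equally available.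

## Route

Step 1
Reactants: 1 2,6-dihydroxybenzoic acid
Product: 2 tert-butyl 2,6-dihydroxybenzoate
Conditions: tert-butyl 2,2,2-trichloroacetimidate (2 equiv), CH2Cl2/cyclohexane, rt
Reagents that add atoms: tert-butyl 2,2,2-trichloroacetimidate, CC(C)(C)OC(=N)C(Cl)(Cl)Cl
Why: Trichloroacetimidate esterification: the strongly acidic carboxylic acid protonates the imidate, which passes a tert-butyl cation to the carboxylate. Without an added acid catalyst the phenols are not alkylated, and room temperature avoids decarboxylation of the electron-rich acid.

Step 2
Reactants: 2 tert-butyl 2,6-dihydroxybenzoate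
Product: 4 tert-butyl 3-formyl-2,6-dihydroxybenzoate, via hydroxymethyl intermediate 3 (not isolated)
Conditions: MgCl2 (anhydrous), Et3N, (CH2O)n, MeCN, reflux; aq. NH4Cl work-up
Reagents that add atoms: paraformaldehyde (formaldehyde), C=O
Why: Magnesium-mediated ortho-formylation of a phenol (Casnati–Skattebøl type): the magnesium phenoxide delivers formaldehyde to C3, the only kind of free ortho position in symmetric 2, giving 3, which a second formaldehyde oxidises by hydride transfer. The basic medium spares the tert-butyl ester and the first formyl group deactivates the ring towards a second one.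

Step 3
Reactants: 4 tert-butyl 3-formyl-2,6-dihydroxybenzoate
Product: 5 tert-butyl 3-formyl-2-hydroxy-6-(triisopropylsilyloxy)benzoate
Conditions: TIPSCl, imidazole, DMF, 0 °C to rt
Reagents that add atoms: chlorotriisopropylsilane, CC(C)[Si](Cl)(C(C)C)C(C)C
Why: Phenol silylation: the C6 hydroxyl is para to the formyl group and flanked on one side only, whereas the C2 hydroxyl lies between ester and formyl group and is hydrogen-bonded to the aldehyde, so the bulky silyl chloride should react at O6.

Step 4
Reactants: 5 tert-butyl 3-formyl-2-hydroxy-6-(triisopropylsilyloxy)benzoate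
Product: 6 tert-butyl 3-formyl-2-methoxy-6-(triisopropylsilyloxy)benzoate
Conditions: MeI, K2CO3, acetone, 50 °C
Reagents that add atoms: iodomethane, CI
Why: Williamson-type O-methylation of the acidic C2 phenol. The hindered triisopropylsilyl ether next to the tert-butyl ester should tolerate anhydrous carbonate in acetone.

Step 5
Reactants: 6 tert-butyl 3-formyl-2-methoxy-6-(triisopropylsilyloxy)benzoate
Product: 7 tert-butyl 3-(hydroxymethyl)-2-methoxy-6-(triisopropylsilyloxy)benzoate
Conditions: NaBH4, MeOH/THF, 0 °C
Reagents that add atoms: none
Why: Borohydride reduction of the aryl aldehyde; the shielded tert-butyl ester is not reduced.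

Step 6
Reactants: 7 tert-butyl 3-(hydroxymethyl)-2-methoxy-6-(triisopropylsilyloxy)benzoate; 8 3-chloro-2-methylpropene
Product: 9 tert-butyl 2-methoxy-3-{[(2-methylprop-2-en-1-yl)oxy]methyl}-6-(triisopropylsilyloxy)benzoate
Conditions: NaH, THF/DMF, 0 °C; then 8, Bu4NI (cat.), 0 °C to rt
Reagents that add atoms: none
Why: Williamson ether synthesis with an allylic chloride activated in situ by iodide. The primary benzylic alkoxide is alkylated faster than it can attack the di-ortho-substituted ester or the hindered silicon.

Step 7
Reactants: 9 tert-butyl 2-methoxy-3-{[(2-methylprop-2-en-1-yl)oxy]methyl}-6-(triisopropylsilyloxy)benzoate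
Product: 12 tert-butyl (S)-3-(1-hydroxy-3-methylbut-3-en-1-yl)-2-methoxy-6-(triisopropylsilyloxy)benzoate, via benzyllithium 10 (not isolated), via lithium alkoxide 11 (not isolated)
Conditions: chiral 2,2′-(propane-2,2-diyl)bis(4-tert-butyl-4,5-dihydrooxazole) (1.1 equiv, of the handedness that delivers the S alcohol), t-BuLi (2 equiv), hexane, −78 °C; then H2O
Reagents that add atoms: none
Why: tert-Butyllithium bound to the bis(oxazoline) removes a benzylic O–CH2 proton of 9, the lithium being held between the C2 methoxy oxygen and the ether oxygen, to give benzyllithium 10. In 10 the carbanion carbon bonds to the alkene CH2 terminus as the O–CH2 bond breaks, a suprafacial [2,3]-sigmatropic shift through a five-membered envelope transition state that gives alkoxide 11 and, after protonation, 12. The closest known reaction type is the enantioselective [2,3]-Wittig rearrangement of benzyl allyl ethers with an alkyllithium and a chiral bis(oxazoline). No ring is closed. The S stereocentre is controlled by the chiral ligand on lithium, which selects one face of the configurationally labile benzylic carbanion before the irreversible shift. Chemoselectivity for benzylic deprotonation over ester attack or ring lithiation rests on the acidity of the α-alkoxy benzylic C–H, the directing methoxy group, the shielded tert-butyl ester and the bulky, non-directing silyl ether. The [2,3] shift is favoured over the [1,2] shift by the low temperature. The symmetric 2-methylallyl terminus means that no alkene geometry and no second stereocentre can arise.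

Step 8
Reactants: 12 tert-butyl (S)-3-(1-hydroxy-3-methylbut-3-en-1-yl)-2-methoxy-6-(triisopropylsilyloxy)benzoate
Product: 13 tert-butyl (S)-3-(1-hydroxy-3-methylbutyl)-2-methoxy-6-(triisopropylsilyloxy)benzoate
Conditions: H2 (1 atm), RhCl(PPh3)3 (cat.), toluene/EtOH, rt
Reagents that add atoms: none
Why: Homogeneous hydrogenation of the 1,1-disubstituted alkene. The rhodium catalyst is preferred to palladium on carbon so that the electron-rich benzylic C–O bond is not hydrogenolysed, and the stereocentre is untouched.

Step 9
Reactants: 13 tert-butyl (S)-3-(1-hydroxy-3-methylbutyl)-2-methoxy-6-(triisopropylsilyloxy)benzoate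
Product: 14 tert-butyl (S)-6-hydroxy-3-(1-hydroxy-3-methylbutyl)-2-methoxybenzoate
Conditions: TBAF, AcOH, THF, 0 °C
Reagents that add atoms: none
Why: Fluoride cleaves the aryl O–Si bond, and acetic acid buffers the phenoxide so that the ester and carbinol are unaffected. The phenol is freed while the chain still carries a hydroxyl, which cannot be expelled from the para position as an acetate would be.

Step 10
Reactants: 15 2-fluoro-5-methylphenol
Product: 16 (2-fluoro-5-methylphenoxy)triisopropylsilane
Conditions: TIPSCl, imidazole, DMF, rt
Reagents that add atoms: chlorotriisopropylsilane, CC(C)[Si](Cl)(C(C)C)C(C)C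
Why: Phenol silylation; the bulky, weakly coordinating silyl ether is chosen so that oxygen does not direct the lithiation that follows.

Step 11
Reactants: 16 (2-fluoro-5-methylphenoxy)triisopropylsilane
Product: 18 2-fluoro-5-methyl-3-(triisopropylsilyloxy)benzaldehyde, via aryllithium 17 (not isolated)
Conditions: s-BuLi, THF, −78 °C; then DMF, −78 °C to 0 °C; H2O
Reagents that add atoms: N,N-dimethylformamide, CN(C)C=O
Why: Directed ortho-lithiation and formylation: with oxygen masked by a non-coordinating bulky group, the C–H next to fluorine is the most acidic ring position and gives 17, which DMF formylates. Keeping 17 at −78 °C prevents loss of LiF to an aryne.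

Step 12
Reactants: 18 2-fluoro-5-methyl-3-(triisopropylsilyloxy)benzaldehyde
Product: 19 2-fluoro-3-hydroxy-5-methylbenzaldehyde
Conditions: TBAF, AcOH, THF, 0 °C
Reagents that add atoms: none
Why: Buffered fluoride desilylation of the aryl silyl ether, which would not survive the carbonate-mediated ether formation.

Step 13
Reactants: 19 2-fluoro-3-hydroxy-5-methylbenzaldehyde
Product: 20 2-fluoro-3-(methoxymethoxy)-5-methylbenzaldehyde
Conditions: MOMCl, i-Pr2NEt, CH2Cl2, 0 °C to rt
Reagents that add atoms: chloromethyl methyl ether, COCCl
Why: O-Alkylation of the phenol to the methoxymethyl ether, which is stable to base and heat and is removed by the acid that cleaves the tert-butyl ester.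

Step 14
Reactants: 14 tert-butyl (S)-6-hydroxy-3-(1-hydroxy-3-methylbutyl)-2-methoxybenzoate; 20 2-fluoro-3-(methoxymethoxy)-5-methylbenzaldehyde
Product: 21 tert-butyl (S)-6-[2-formyl-6-(methoxymethoxy)-4-methylphenoxy]-3-(1-hydroxy-3-methylbutyl)-2-methoxybenzoate
Conditions: K2CO3, DMF, 110 °C
Reagents that add atoms: none
Why: Nucleophilic aromatic substitution by addition–elimination: the potassium phenoxide of 14 attacks the fluorine-bearing carbon of 20, the anionic adduct is stabilised by the ortho formyl group, and fluoride leaves. Carbonate deprotonates only the phenol, and the secondary alcohol neither competes nor can be lost from the para position.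

Step 15
Reactants: 21 tert-butyl (S)-6-[2-formyl-6-(methoxymethoxy)-4-methylphenoxy]-3-(1-hydroxy-3-methylbutyl)-2-methoxybenzoate
Product: 22 tert-butyl (S)-3-(1-acetoxy-3-methylbutyl)-6-[2-formyl-6-(methoxymethoxy)-4-methylphenoxy]-2-methoxybenzoate
Conditions: Ac2O, pyridine, DMAP (cat.), CH2Cl2, 0 °C to rt
Reagents that add atoms: acetic anhydride, CC(=O)OC(C)=O
Why: DMAP-catalysed acylation of the secondary benzylic alcohol. The carbinol C–O bond is not broken, so the S configuration is retained, and the aryl aldehyde is inert.

Step 16
Reactants: 22 tert-butyl (S)-3-(1-acetoxy-3-methylbutyl)-6-[2-formyl-6-(methoxymethoxy)-4-methylphenoxy]-2-methoxybenzoate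
Product: 23 tert-butyl (S)-3-(1-acetoxy-3-methylbutyl)-2-methoxy-6-{2-(methoxymethoxy)-4-methyl-6-[(E)-3-oxobut-1-en-1-yl]phenoxy}benzoate
Conditions: Ph3P=CHC(O)CH3, toluene, 90 °C
Reagents that add atoms: 1-(triphenylphosphoranylidene)propan-2-one, CC(=O)C=P(c1ccccc1)(c1ccccc1)c1ccccc1
Why: Wittig olefination with a ketone-stabilised ylide, which reacts only with the aldehyde and gives the E enone. The neutral conditions spare the acetate and both esters.

Step 17
Reactants: 23 tert-butyl (S)-3-(1-acetoxy-3-methylbutyl)-2-methoxy-6-{2-(methoxymethoxy)-4-methyl-6-[(E)-3-oxobut-1-en-1-yl]phenoxy}benzoate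
Product: 24 (S)-3-(1-acetoxy-3-methylbutyl)-6-{2-hydroxy-4-methyl-6-[(E)-3-oxobut-1-en-1-yl]phenoxy}-2-methoxybenzoic acid
Conditions: TFA/CH2Cl2 (1:4), 0 °C to rt
Reagents that add atoms: none
Why: Acidolysis: the tert-butyl ester loses isobutene through the tert-butyl cation and the methoxymethyl acetal is cleaved through its oxocarbenium ion. The benzylic acetate should survive because ring A is a poor donor to a benzylic cation: the carboxyl group is meta, the C2 methoxy group is twisted out of plane, and the aryloxy lone pair is shared with the acceptor-substituted ring B.

## Compound list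

1 | 2,6-dihydroxybenzoic acid | O=C(O)c1c(O)cccc1O | starting material
2 | tert-butyl 2,6-dihydroxybenzoate | CC(C)(C)OC(=O)c1c(O)cccc1O | intermediate
3 | tert-butyl 2,6-dihydroxy-3-(hydroxymethyl)benzoate (present as its magnesium phenoxide, not isolated) | CC(C)(C)OC(=O)c1c(O)ccc(CO)c1O | intermediate
4 | tert-butyl 3-formyl-2,6-dihydroxybenzoate | CC(C)(C)OC(=O)c1c(O)ccc(C=O)c1O | intermediate
5 | tert-butyl 3-formyl-2-hydroxy-6-(triisopropylsilyloxy)benzoate | CC(C)(C)OC(=O)c1c(O[Si](C(C)C)(C(C)C)C(C)C)ccc(C=O)c1O | intermediate
6 | tert-butyl 3-formyl-2-methoxy-6-(triisopropylsilyloxy)benzoate | COc1c(C=O)ccc(O[Si](C(C)C)(C(C)C)C(C)C)c1C(=O)OC(C)(C)C | intermediate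
7 | tert-butyl 3-(hydroxymethyl)-2-methoxy-6-(triisopropylsilyloxy)benzoate | COc1c(CO)ccc(O[Si](C(C)C)(C(C)C)C(C)C)c1C(=O)OC(C)(C)C | intermediate
8 | 3-chloro-2-methylpropene | CC(=C)CCl | starting material
9 | tert-butyl 2-methoxy-3-{[(2-methylprop-2-en-1-yl)oxy]methyl}-6-(triisopropylsilyloxy)benzoate | COc1c(COCC(C)=C)ccc(O[Si](C(C)C)(C(C)C)C(C)C)c1C(=O)OC(C)(C)C | intermediate
10 | tert-butyl 3-{lithio[(2-methylprop-2-en-1-yl)oxy]methyl}-2-methoxy-6-(triisopropylsilyloxy)benzoate (ligand-bound α-alkoxybenzyllithium, not isolated) | COc1c(C([Li])OCC(C)=C)ccc(O[Si](C(C)C)(C(C)C)C(C)C)c1C(=O)OC(C)(C)C | intermediate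
11 | lithium (S)-1-[3-(tert-butoxycarbonyl)-2-methoxy-4-(triisopropylsilyloxy)phenyl]-3-methylbut-3-en-1-olate (not isolated) | COc1c([C@H](CC(C)=C)O[Li])ccc(O[Si](C(C)C)(C(C)C)C(C)C)c1C(=O)OC(C)(C)C | intermediate
12 | tert-butyl (S)-3-(1-hydroxy-3-methylbut-3-en-1-yl)-2-methoxy-6-(triisopropylsilyloxy)benzoate | COc1c([C@H](CC(C)=C)O)ccc(O[Si](C(C)C)(C(C)C)C(C)C)c1C(=O)OC(C)(C)C | intermediate
13 | tert-butyl (S)-3-(1-hydroxy-3-methylbutyl)-2-methoxy-6-(triisopropylsilyloxy)benzoate | COc1c([C@H](CC(C)C)O)ccc(O[Si](C(C)C)(C(C)C)C(C)C)c1C(=O)OC(C)(C)C | intermediate
14 | tert-butyl (S)-6-hydroxy-3-(1-hydroxy-3-methylbutyl)-2-methoxybenzoate | COc1c([C@H](CC(C)C)O)ccc(O)c1C(=O)OC(C)(C)C | intermediate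
15 | 2-fluoro-5-methylphenol | Cc1ccc(F)c(O)c1 | starting material
16 | (2-fluoro-5-methylphenoxy)triisopropylsilane | Cc1ccc(F)c(O[Si](C(C)C)(C(C)C)C(C)C)c1 | intermediate
17 | [2-fluoro-5-methyl-3-(triisopropylsilyloxy)phenyl]lithium (not isolated) | Cc1cc([Li])c(F)c(O[Si](C(C)C)(C(C)C)C(C)C)c1 | intermediate
18 | 2-fluoro-5-methyl-3-(triisopropylsilyloxy)benzaldehyde | Cc1cc(C=O)c(F)c(O[Si](C(C)C)(C(C)C)C(C)C)c1 | intermediate
19 | 2-fluoro-3-hydroxy-5-methylbenzaldehyde | Cc1cc(C=O)c(F)c(O)c1 | intermediate
20 | 2-fluoro-3-(methoxymethoxy)-5-methylbenzaldehyde | Cc1cc(C=O)c(F)c(OCOC)c1 | intermediate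
21 | tert-butyl (S)-6-[2-formyl-6-(methoxymethoxy)-4-methylphenoxy]-3-(1-hydroxy-3-methylbutyl)-2-methoxybenzoate | COc1c([C@H](CC(C)C)O)ccc(Oc2c(OCOC)cc(C)cc2C=O)c1C(=O)OC(C)(C)C | intermediate
22 | tert-butyl (S)-3-(1-acetoxy-3-methylbutyl)-6-[2-formyl-6-(methoxymethoxy)-4-methylphenoxy]-2-methoxybenzoate | COc1c([C@H](CC(C)C)OC(C)=O)ccc(Oc2c(OCOC)cc(C)cc2C=O)c1C(=O)OC(C)(C)C | intermediate
23 | tert-butyl (S)-3-(1-acetoxy-3-methylbutyl)-2-methoxy-6-{2-(methoxymethoxy)-4-methyl-6-[(E)-3-oxobut-1-en-1-yl]phenoxy}benzoate | COc1c([C@H](CC(C)C)OC(C)=O)ccc(Oc2c(OCOC)cc(C)cc2/C=C/C(C)=O)c1C(=O)OC(C)(C)C | intermediate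
24 | (S)-3-(1-acetoxy-3-methylbutyl)-6-{2-hydroxy-4-methyl-6-[(E)-3-oxobut-1-en-1-yl]phenoxy}-2-methoxybenzoic acid | COc1c([C@H](CC(C)C)OC(C)=O)ccc(Oc2c(O)cc(C)cc2/C=C/C(C)=O)c1C(=O)O | target

## Step count and least certain steps

Total step count: 17. Longest linear sequence: 13 steps (steps 1–9 and 14–17); the ring B branch (steps 10–13) joins at step 14.

Step 7 (key step). The most likely failure is poor facial discrimination at the benzylic carbanion, because the ligand has to differentiate the faces of a rapidly inverting lithium species on a ring with three neighbouring substituents. The other risks are addition of the alkyllithium to the ester, deprotonation on the ring, or a competing [1,2]-shift if the temperature drifts. Fallback: the C–C bond and the stereocentre would be made by carbonyl addition instead of rearrangement. Setting out from alcohol 7 and chloride 8, an iridium-catalysed transfer-hydrogenative 2-methylallylation would be used. The cyclometalated catalyst is assembled from [Ir(cod)Cl]2, a chiral bisphosphine of the SEGPHOS type (the enantiomer that leads to the S alcohol) and 4-chloro-3-nitrobenzoic acid, with Cs2CO3 in THF at 50–70 °C. It dehydrogenates 7 to aldehyde 6 in situ and adds the 2-methylallyl unit from 8 to one face of the carbonyl, returning to the route at 12. No new compound arises on this path (F0).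

Step 14. The substitution may be too slow. The fluoride of 20 has one activating formyl group but two donors (ortho alkoxy, para methyl), and the phenoxide of 14 is hindered and weakened by the ortho ester, so long heating could degrade the aldehyde. Fallback: a copper-catalysed Ullmann ether synthesis with an aryl iodide in place of the fluoride. 3-Hydroxy-5-methylbenzaldehyde F1 (assumed purchasable) would be converted with MOMCl and i-Pr2NEt into 3-(methoxymethoxy)-5-methylbenzaldehyde F2. The aldehyde would be masked in situ as its α-amino alkoxide with lithium N,N,N′-trimethylethylenediamide, lithiated with n-BuLi at the position between the two directing groups and quenched with I2, giving 2-iodo-3-(methoxymethoxy)-5-methylbenzaldehyde F3 on work-up. Coupling of F3 with phenol 14 (CuI, picolinic acid, K3PO4, DMSO, 90 °C) would return to the route at 21.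

Step 17. Acid-induced ionisation at the benzylic C–O bond would cost the acetate or erode the configuration. The fragment released from the methoxymethyl group could also alkylate the freed phenol ring, or the acid could act on the enone. Fallback: the acid-labile groups would be removed before the enone is made, and by silyl transfer instead of protonolysis. Setting out from aldehyde 22, TMSOTf with 2,2′-bipyridyl in CH2Cl2 at 0 °C should convert the tert-butyl ester and the methoxymethyl ether into trimethylsilyl (S)-3-(1-acetoxy-3-methylbutyl)-6-[2-formyl-4-methyl-6-(trimethylsilyloxy)phenoxy]-2-methoxybenzoate F4. Aqueous methanol would hydrolyse it to (S)-3-(1-acetoxy-3-methylbutyl)-6-(2-formyl-6-hydroxy-4-methylphenoxy)-2-methoxybenzoic acid F5. Olefination of F5 with the ylide of step 16 (excess, with one equivalent of i-Pr2NEt to hold the acid as its salt, toluene, 80 °C) and acidic work-up would give 24 directly.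

Step 2. Formylation may be sluggish, or a second formylation may occur at C5, because both phenols and the ester bind magnesium together. Fallback: the carbon would be introduced through a halide. Setting out from 2, NBS in MeCN at 0 °C should give tert-butyl 3-bromo-2,6-dihydroxybenzoate F6. Silylation as in step 3 should give tert-butyl 3-bromo-2-hydroxy-6-(triisopropylsilyloxy)benzoate F7, and methylation as in step 4 should give tert-butyl 3-bromo-2-methoxy-6-(triisopropylsilyloxy)benzoate F8. Bromine–magnesium exchange on F8 with i-PrMgCl·LiCl in THF, followed by DMF, would return to the route at aldehyde 6.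

## Further compounds

F0 | step 7 | none | none
F1 | step 14 | 3-hydroxy-5-methylbenzaldehyde | Cc1cc(O)cc(C=O)c1
F2 | step 14 | 3-(methoxymethoxy)-5-methylbenzaldehyde | Cc1cc(OCOC)cc(C=O)c1
F3 | step 14 | 2-iodo-3-(methoxymethoxy)-5-methylbenzaldehyde | Cc1cc(C=O)c(I)c(OCOC)c1
F4 | step 17 | trimethylsilyl (S)-3-(1-acetoxy-3-methylbutyl)-6-[2-formyl-4-methyl-6-(trimethylsilyloxy)phenoxy]-2-methoxybenzoate | COc1c([C@H](CC(C)C)OC(C)=O)ccc(Oc2c(O[Si](C)(C)C)cc(C)cc2C=O)c1C(=O)O[Si](C)(C)C
F5 | step 17 | (S)-3-(1-acetoxy-3-methylbutyl)-6-(2-formyl-6-hydroxy-4-methylphenoxy)-2-methoxybenzoic acid | COc1c([C@H](CC(C)C)OC(C)=O)ccc(Oc2c(O)cc(C)cc2C=O)c1C(=O)O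
F6 | step 2 | tert-butyl 3-bromo-2,6-dihydroxybenzoate | CC(C)(C)OC(=O)c1c(O)ccc(Br)c1O
F7 | step 2 | tert-butyl 3-bromo-2-hydroxy-6-(triisopropylsilyloxy)benzoate | CC(C)(C)OC(=O)c1c(O[Si](C(C)C)(C(C)C)C(C)C)ccc(Br)c1O
F8 | step 2 | tert-butyl 3-bromo-2-methoxy-6-(triisopropylsilyloxy)benzoate | COc1c(Br)ccc(O[Si](C(C)C)(C(C)C)C(C)C)c1C(=O)OC(C)(C)C
A1 | alternative 1 | (S)-3-(1-acetoxy-3-methylbutyl)-6-[2-formyl-6-(methoxymethoxy)-4-methylphenoxy]-2-methoxybenzoic acid | COc1c([C@H](CC(C)C)OC(C)=O)ccc(Oc2c(OCOC)cc(C)cc2C=O)c1C(=O)O
A2 | alternative 1 | 2-formyl-6-(methoxymethoxy)-4-methylphenyl (S)-3-(1-acetoxy-3-methylbutyl)-6-hydroxy-2-methoxybenzoate | COc1c([C@H](CC(C)C)OC(C)=O)ccc(O)c1C(=O)Oc1c(OCOC)cc(C)cc1C=O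
A3 | alternative 2 | tert-butyl (S)-3-(1-acetoxy-3-methylbutyl)-6-[2-(1,3-dioxolan-2-yl)-6-(methoxymethoxy)-4-methylphenoxy]-2-methoxybenzoate | COc1c([C@H](CC(C)C)OC(C)=O)ccc(Oc2c(OCOC)cc(C)cc2C2OCCO2)c1C(=O)OC(C)(C)C
A4 | alternative 2 | tert-butyl 6-[2-(1,3-dioxolan-2-yl)-6-(methoxymethoxy)-4-methylphenoxy]-3-iodo-2-methoxybenzoate | COc1c(I)ccc(Oc2c(OCOC)cc(C)cc2C2OCCO2)c1C(=O)OC(C)(C)C
A5 | alternative 2 | 1-chloro-3-methylbutyl acetate (racemic) | CC(C)CC(Cl)OC(C)=O
A6 | alternative 3 | (S)-3-(1-acetoxy-3-methylbutyl)-6-[2-bromo-6-(methoxymethoxy)-4-methylphenoxy]-2-methoxybenzoic acid | COc1c([C@H](CC(C)C)OC(C)=O)ccc(Oc2c(OCOC)cc(C)cc2Br)c1C(=O)O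
A7 | alternative 3 | (S)-1-[2-methoxy-4-(trifluoromethanesulfonyloxy)-3-(trimethylsilyl)phenyl]-3-methylbutyl acetate | COc1c([C@H](CC(C)C)OC(C)=O)ccc(OS(=O)(=O)C(F)(F)F)c1[Si](C)(C)C
A8 | alternative 3 | 2-bromo-6-(methoxymethoxy)-4-methylphenol | Cc1cc(Br)c(O)c(OCOC)c1
A9 | alternative 3 | carbon dioxide | O=C=O
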